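G leaves these flasks slowly, over minutes, and such a decline can be read in logarithms.

| setting | noon | dusk | summer | ash | birch |
|---|---|---|---|---|---|
| G | 34 mM | 66 mM | 130 mM | 120 mM | 40 mM |
| X | 11 mM (held) | 11 mM (held) | 11 mM (held) | 11 mM (held) | 11 mM (held) |
| remark | run made earlier | run made earlier | run made earlier |  |  |
| time |  |  |  | 10 min | 6.0 min |

| run | time / min | Q / % | G / % |
|---|---|---|---|
| noon | 1.33 | 32 | 60 |
| noon | 2.50 | 48 | 44 |
| noon | 4.00 | 65 | 24 |
| noon | 5.00 | 75 | 14 |
| noon | 6.00 | 77 | 12 |
| dusk | 0.500 | 11 | 87 |
| dusk | 1.50 | 29 | 62 |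
| dusk | 3.00 | 52 | 39 |
| dusk | 4.00 | 62 | 25 |
| dusk | 6.00 | 78 | 15 |
| summer | 1.33 | 25 | 76 |
| summer | 2.50 | 40 | 53 |
| summer | 4.00 | 56 | 32 |
| summer | 5.00 | 62 | 22 |
| summer | 6.00 | 71 | 14 |

(readings scatter by 2 percentage points)

- which one finishes higher in amount of Q, in percent of the G charged ("neither" within 2 percentage points) (ash / birch / neither)
- amount of Q at the end, in percent of the G charged, ash
- amount of Q at the end, in percent of the G charged, birch

- the analysis behind the earlier runs scatters by 2 percentage points, standard deviation
- at the start none of X is in solution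

At 6.00 min, noon, dusk and summer show G at 12%, 15% and 14% of the charge, a spread of 3 percentage points against a scatter of 2 points. So one figure is taken for the three charges, as an estimate:

decade time = 6.00 min / 0.866 = 6.93 min

This decade time is the time [G] takes to fall by a factor of 10. It treats the decay as pseudo-first-order, with X held. Dividing each run time by it gives the power of 10 that G has lost:

G left in birch = 13.6%; G left in ash = 3.60%

The next link is the selectivity, Q made per G gone, taken from the last reading of the run nearest in charge:

noon, for birch: 87.5%, so Q = 75.6%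

summer, for ash: 82.6%, so Q = 79.6%

The weak link is that each selectivity rests on one reading of Q. Summing Q and G gone over every reading of a run reforges it:

noon: 85.8%, so birch Q = 74.2%

summer: 83.8%, so ash Q = 80.8%

On this reckoning ash stands higher than birch by 6.6 points, beyond the margin of 2 points.

The forecast, made apart from this reckoning and 2.3 points higher on birch, names ash, with 81% for ash and 76.5% for birch: “Ash finishes higher, but only modestly.”

The flasks give 81.4% for ash and 76.6% for birch, so ash finishes higher.

    X ⇌ E, rate k1*(csat - [E]) (kL = 0.0950 s⁻¹)
    G → D (k = 8.00 × 10⁻⁴ s⁻¹)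
    E → L (k = 0.00140 s⁻¹)
    G + E → Q (k = 0.550 M⁻¹ s⁻¹)

The reckoning lies 0.60 points under ash and 2.4 points under birch, against a scatter of 2 points. In birch, the dissolved gas [E] stands at 9.98 mM at 3.00 min and at 10.6 mM at 6.00 min, with saturation at 11 mM. The neighbouring flask, birch stopped at 2.5 min, gets the same reckoning: G left 43.6% and Q 48.4%. That flask holds [E] at 9.82 mM, G at 42.9% and Q at 48.8%.

The data were generated by integration with made-up constants; the scatter is artificial.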